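**Retrosynthetic overview**
1. The C6–alkenyl bond is made last: Suzuki–Miyaura coupling of a 6-iodo oxepinoflavone with an (E)-alkenylboronate, then ester cleavage.
2. Key step: the oxepine C(sp3)–O2' bond, by asymmetric epoxidation of a 3-prenyl group and in-flask 7-exo phenoxide opening; this sets the only stereocentre, (S).
3. The 3-prenylflavone triol comes from a Claisen condensation/cyclodehydration (closing pyranone ring C through O1–C2) of an α-prenylated 2,6-dihydroxy-4-methoxyphenyl ketone with MOM-protected methyl 2,4-dihydroxybenzoate.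
4. Ring order: rings A and B are bought as benzenoid building blocks, ring C is closed first and the oxepine ring second. The C6 side chain is added only after the prenyl alkene has been consumed.

Assumption: the stereocentre in the SMILES is read as (S); names use flavone numbering (O1, C2, C3, C4=O, ring A C5–C8, ring B C1'–C6'), "prenyl" = 3-methylbut-2-enyl, and "oxepinoflavone" = flavone bridged C3–CH2–CH[C(CH3)2OH]–O–C2'.

Step 1
Reactants: 1 2',6'-dihydroxy-4'-methoxyacetophenone; 2 prenyl bromide (1-bromo-3-methylbut-2-ene)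
Product: 3 1-(2,6-dihydroxy-4-methoxyphenyl)-5-methylhex-4-en-1-one
Conditions: LiN(iPr)2 (3.3 equiv), THF–DMPU, −78 °C; then 2 (1.0 equiv), −78 to −20 °C
Reagents that add atoms: none
Why: Enolate alkylation – in the trilithium salt the ketone enolate carbon is far more nucleophilic than the chelated lithium phenoxides at low temperature, so the allylic bromide is taken up by SN2 C-alkylation at the α-carbon; no stereocentre is formed.

Step 2
Reactants: 4 methyl 2,4-dihydroxybenzoate
Product: 5 methyl 2,4-bis(methoxymethoxy)benzoate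
Conditions: NaH (2.5 equiv), MOMCl (2.5 equiv), DMF, 0 °C to rt
Reagents that add atoms: chloromethyl methyl ether (MOMCl), COCCl
Why: Williamson-type O-alkylation of both sodium phenoxides (MOM protection) gives a non-acidic ester electrophile for the Claisen step, with groups that fall off in the acid used next.

Step 3
Reactants: 3 1-(2,6-dihydroxy-4-methoxyphenyl)-5-methylhex-4-en-1-one; 5 methyl 2,4-bis(methoxymethoxy)benzoate
Product: 8 5,2',4'-trihydroxy-7-methoxy-3-prenylflavone, via diketone 6 (not isolated), via MOM-protected flavone 7 (not isolated)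
Conditions: LiN(SiMe3)2 (4.5 equiv), THF, −78 to 60 °C; then 3 M HCl, MeOH, 60 °C
Reagents that add atoms: none
Why: Crossed Claisen condensation of the ketone polyanion with the non-enolisable ester (pulled forward by deprotonation of diketone 6), then acid-catalysed cyclodehydration through a ring-A hydroxyl (the two are equivalent and free before the ring-B MOM ether is cleaved, so a single flavone 7 forms) and acetal cleavage of both MOM groups; prenyl side chains survive methanolic HCl at this temperature.

Step 4
Reactants: 8 5,2',4'-trihydroxy-7-methoxy-3-prenylflavone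
Product: 10 (S)-oxepinoflavone [5,4'-dihydroxy-7-methoxyflavone bridged C3–CH2–CH(CMe2OH)–O–C2'], via (R)-epoxide 9 (not isolated)
Conditions: D-fructose-derived Shi ketone (0.3 equiv), 30% aq H2O2 (4 equiv), MeCN–EtOH–CH2Cl2 (1:1:2), 2 M aq K2CO3 (EDTA 4×10−4 M), 0 °C, 10 h; then 35 °C, 4 h
Reagents that add atoms: hydrogen peroxide, OO
Why: Proposed new method: a ketone-catalysed (Shi) asymmetric epoxidation run directly on the unprotected triphenol and coupled in the same flask to phenoxide ring closure – the dioxirane formed from the D-fructose-derived ketone and H2O2/MeCN transfers oxygen through the spiro transition state to the only electron-rich isolated alkene (the trisubstituted prenyl C=C) to give the (R)-epoxide 9, and the ring-B 2'-phenoxide present at pH 11, held next to the epoxide by the C2–C1' axis, opens it by 7-exo-tet SN2 attack at the secondary carbon (not 8-endo at the tertiary carbon) with inversion, which sets the (S) centre and leaves the tertiary alcohol; the delocalised, vinylogous-carboxylate phenoxides should be oxidised much more slowly than the alkene; the closest known reaction type is Shi epoxidation of O-silylated ortho-prenylphenols followed by a separate fluoride-triggered 5-exo epoxide opening to 2-(2-hydroxypropan-2-yl)dihydrobenzofurans, which has not been shown with free phenols in the oxidation or for closure of a seven-membered ring.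

Step 5
Reactants: 10 (S)-oxepinoflavone
Product: 11 4'-O-pivalate of 10
Conditions: PivCl (1.05 equiv), K2CO3, acetone, 0 °C
Reagents that add atoms: pivaloyl chloride, CC(C)(C)C(=O)Cl
Why: Base-mediated O-acylation is selective for the 4'-phenoxide (most acidic and unhindered; 5-OH is locked in the hydrogen bond to C4=O and the tertiary alcohol is inert), and the ester deactivates ring B for the following electrophilic substitution.

Step 6
Reactants: 11 4'-O-pivalate of 10
Product: 12 6-iodo-4'-O-pivalate
Conditions: BnMe3N·ICl2 (1.05 equiv), CaCO3, CH2Cl2–MeOH (5:2), rt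
Reagents that add atoms: benzyltrimethylammonium dichloroiodate, C[N+](C)(C)Cc1ccccc1.Cl[I-]Cl
Why: Electrophilic aromatic iodination – in 5-hydroxy-7-methoxyflavones the chelated 5-OH directs the iodonium equivalent to C6 rather than C8, ring B is deactivated by the pivalate and no alkene is left in the molecule; the stereocentre is not involved.

Step 7
Reactants: 13 3-methylbut-1-yne; 14 pinacolborane
Product: 15 (E)-4,4,5,5-tetramethyl-2-(3-methylbut-1-enyl)-1,3,2-dioxaborolane
Conditions: Cp2Zr(H)Cl (5 mol%), Et3N (10 mol%), neat, sealed tube, 60 °C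
Reagents that add atoms: none
Why: Zirconium-catalysed syn hydroboration of the terminal alkyne places boron on the terminal carbon and gives only the (E)-alkenylboronate.

Step 8
Reactants: 12 6-iodo-4'-O-pivalate; 15 (E)-4,4,5,5-tetramethyl-2-(3-methylbut-1-enyl)-1,3,2-dioxaborolane
Product: 17 CNP0216454.2 (target), via coupled pivalate 16 (not isolated)
Conditions: Pd(OAc)2 (5 mol%), SPhos (10 mol%), K3PO4 (3 equiv), 1,4-dioxane–H2O (4:1), 80 °C; then MeOH, 60 °C
Reagents that add atoms: none
Why: Suzuki–Miyaura coupling (the dialkylbiarylphosphine ligand handles the di-ortho-substituted electron-rich iodide) proceeds with retention of the (E) geometry, and the phosphate base then methanolyses the aryl pivalate in the same flask; the (S) centre is remote and untouched.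

**Compound list**
1 | 2',6'-dihydroxy-4'-methoxyacetophenone | CC(=O)c1c(O)cc(OC)cc1O | starting material
2 | prenyl bromide (1-bromo-3-methylbut-2-ene) | CC(C)=CCBr | starting material
3 | 1-(2,6-dihydroxy-4-methoxyphenyl)-5-methylhex-4-en-1-one | CC(C)=CCCC(=O)c1c(O)cc(OC)cc1O | intermediate
4 | methyl 2,4-dihydroxybenzoate | COC(=O)c1ccc(O)cc1O | starting material
5 | methyl 2,4-bis(methoxymethoxy)benzoate | COC(=O)c1ccc(OCOC)cc1OCOC | intermediate
6 | diketone (not isolated): 1-[2,4-bis(methoxymethoxy)phenyl]-3-(2,6-dihydroxy-4-methoxyphenyl)-2-(3-methylbut-2-enyl)propane-1,3-dione | COc1cc(O)c(C(=O)C(CC=C(C)C)C(=O)c2ccc(OCOC)cc2OCOC)c(O)c1 | intermediate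
7 | MOM-protected flavone (not isolated): 5-hydroxy-7-methoxy-2',4'-bis(methoxymethoxy)-3-prenylflavone | COc1cc(O)c2c(c1)oc(-c1ccc(OCOC)cc1OCOC)c(CC=C(C)C)c2=O | intermediate
8 | 5,2',4'-trihydroxy-7-methoxy-3-prenylflavone [2-(2,4-dihydroxyphenyl)-5-hydroxy-7-methoxy-3-(3-methylbut-2-enyl)chromen-4-one] | COc1cc(O)c2c(c1)oc(-c1ccc(O)cc1O)c(CC=C(C)C)c2=O | intermediate
9 | (R)-epoxide (not isolated): 2-(2,4-dihydroxyphenyl)-3-{[(2R)-3,3-dimethyloxiran-2-yl]methyl}-5-hydroxy-7-methoxychromen-4-one | COc1cc(O)c2c(c1)oc(-c1ccc(O)cc1O)c(C[C@H]1OC1(C)C)c2=O | intermediate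
10 | (S)-oxepinoflavone: 5,4'-dihydroxy-7-methoxyflavone bridged C3–CH2–CH[C(CH3)2OH]–O–C2', (S) at the bridge CH | COc1cc2oc3c(c(=O)c2c(O)c1)C[C@@H](C(C)(C)O)Oc1cc(O)ccc1-3 | intermediate
11 | 4'-O-pivalate of 10, (S) | COc1cc2oc3c(c(=O)c2c(O)c1)C[C@@H](C(C)(C)O)Oc1cc(OC(=O)C(C)(C)C)ccc1-3 | intermediate
12 | 6-iodo-4'-O-pivalate, (S): iodine on ring A between 5-OH and 7-OMe | COc1cc2oc3c(c(=O)c2c(O)c1I)C[C@@H](C(C)(C)O)Oc1cc(OC(=O)C(C)(C)C)ccc1-3 | intermediate
13 | 3-methylbut-1-yne | CC(C)C#C | starting material
14 | pinacolborane (4,4,5,5-tetramethyl-1,3,2-dioxaborolane) | CC1(C)OBOC1(C)C | starting material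
15 | (E)-4,4,5,5-tetramethyl-2-(3-methylbut-1-enyl)-1,3,2-dioxaborolane | CC(C)/C=C/B1OC(C)(C)C(C)(C)O1 | intermediate
16 | coupled pivalate (not isolated): 4'-O-pivalate of the target, (S), 6-[(E)-3-methylbut-1-enyl] | COc1cc2oc3c(c(=O)c2c(O)c1/C=C/C(C)C)C[C@@H](C(C)(C)O)Oc1cc(OC(=O)C(C)(C)C)ccc1-3 | intermediate
17 | CNP0216454.2: (S)-oxepinoflavone 10 carrying (E)-3-methylbut-1-enyl at C6 | COc1cc2oc3c(c(=O)c2c(O)c1/C=C/C(C)C)C[C@@H](C(C)(C)O)Oc1cc(O)ccc1-3 | target

**Step count and risks**
Total steps: 8. Longest linear sequence: 6 (steps 1, 3, 4, 5, 6, 8, from compound 1).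

Three steps most likely to fail:

- Step 4 (the new reaction). Risks: oxidation of the free phenoxides by the dioxirane, slow seven-membered ring closure, and ee below about 90%. The fallback uses known chemistry, sets out from 8 and comes back at 10. Compound 8 is silylated on the two ring-B phenols (TBSCl, imidazole, DMF; the chelated 5-OH does not react) to give the 2',4'-bis(tert-butyldimethylsilyl) ether F1. Conventional biphasic Shi epoxidation of this ether (D-fructose-derived ketone, KHSO5 as the triple salt 2KHSO5·KHSO4·K2SO4, K2CO3, pH 10.5, MeCN–dimethoxymethane, 0 °C) gives the silylated (R)-epoxide F2, which is isolated. Bu4NF in THF then removes both silyl groups, and the freed 2'-phenoxide opens the epoxide 7-exo with inversion to give 10.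

- Step 3. Risk: the α-substituted enolate of 3 may add sluggishly to the ortho-substituted ester. The fallback sets out from 1 (with 5) and comes back at 6; it also makes step 1 unnecessary. The trianion of 1 (LiN(SiMe3)2, THF) is condensed with 5 at the unhindered methyl group to give the α-unsubstituted diketone F3. Tsuji–Trost C-prenylation (Pd(PPh3)4, prenyl acetate, K2CO3, THF, 50 °C) then gives 6; O-allylation of the phenols is reversible under palladium catalysis, C-allylation of the diketone is not. Compound 6 is taken through the HCl/MeOH stage of step 3 to 8.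

- Step 8. Risks: slow coupling at the di-ortho-substituted, phenoxide-bearing iodide, and protodeiodination. The fallback sets out from 12 and comes back at 16. Sonogashira coupling of 12 with 13 (Pd(PPh3)2Cl2, CuI, Et3N, DMF, 25 °C) gives the 6-(3-methylbut-1-ynyl) pivalate F4; a linear alkyne is far less sensitive to the two ortho groups, and room temperature avoids benzofuran formation. Semi-hydrogenation (Pd/CaCO3 poisoned with Pb(OAc)2, quinoline, H2, EtOAc) gives the (Z)-alkene F5. Thiyl-radical isomerisation (catalytic PhSSPh, visible light) converts this to the conjugated (E)-alkene 16, whose pivalate is methanolysed as in step 8.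

**Further compounds**
F1 | step 4 | 2',4'-bis(tert-butyldimethylsilyl) ether of 8 | COc1cc(O)c2c(c1)oc(-c1ccc(O[Si](C)(C)C(C)(C)C)cc1O[Si](C)(C)C(C)(C)C)c(CC=C(C)C)c2=O
F2 | step 4 | silylated (R)-epoxide: 2',4'-bis(tert-butyldimethylsilyl) ether of 9 | COc1cc(O)c2c(c1)oc(-c1ccc(O[Si](C)(C)C(C)(C)C)cc1O[Si](C)(C)C(C)(C)C)c(C[C@H]1OC1(C)C)c2=O
F3 | step 3 | α-unsubstituted diketone: 1-[2,4-bis(methoxymethoxy)phenyl]-3-(2,6-dihydroxy-4-methoxyphenyl)propane-1,3-dione | COc1cc(O)c(C(=O)CC(=O)c2ccc(OCOC)cc2OCOC)c(O)c1
F4 | step 8 | 6-(3-methylbut-1-ynyl) pivalate, (S) | COc1cc2oc3c(c(=O)c2c(O)c1C#CC(C)C)C[C@@H](C(C)(C)O)Oc1cc(OC(=O)C(C)(C)C)ccc1-3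
F5 | step 8 | (Z)-alkene pivalate, (S), 6-[(Z)-3-methylbut-1-enyl] | COc1cc2oc3c(c(=O)c2c(O)c1/C=C\C(C)C)C[C@@H](C(C)(C)O)Oc1cc(OC(=O)C(C)(C)C)ccc1-3
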